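**Plan**
- Retrosynthesis: the 4'-O-pivalate is removed last; the C6 and C8 prenyl groups go back, through cross-metathesis, to allyl groups delivered from O7 and O5 by Claisen rearrangement.
- Ring C is then cut at O1–C8a and C4–C4a: ring A becomes 3,5-bis(methoxymethoxy)benzyne, and C2–C3–C4 with ring B becomes the enolate of an α-formyl arylacetate.
- This cut is possible because O1 and the carbonyl carbon C4 sit on the adjacent ring-A carbons C8a and C4a, and the C5 oxygen next to C4a polarises the aryne so that oxygen adds at C8a and the carbanion, hence C4, ends at C4a.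
- Forward: ring B is built from 2,4-dihydroxybenzaldehyde (3'-prenyl, 4'-O-pivalate, 2'-OMe) and extended in one step to the enol ester; the ring-A silyl triflate comes from phloroglucinol; the annulation closes ring C and gives the isoflavone core.
- Endgame: MOM removal, O-allylation at O5 and O7, double Claisen rearrangement, allyl-to-prenyl metathesis, pivalate methanolysis.
- Stereochemistry: the target has no stereocentre; the Z enol geometry (oxygen cis to the ester) needed for ring closure is held by the internal hydrogen bond and equilibrates in the enolate.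

Key step: step 9

Remark: positions are numbered as in chromen-4-one (O1, C2–C8a; ring B primed). The enol partner is carried as its ethyl ester because it is made from ethyl diazoacetate, so ethoxide is the leaving group in the ring closure.

**Route**

Step 1
Reactants: 1 2,4-dihydroxybenzaldehyde; 2 prenyl bromide (1-bromo-3-methylbut-2-ene)
Product: 3 2,4-dihydroxy-3-(3-methylbut-2-enyl)benzaldehyde
Conditions: KOH (10% aq), 0 °C to rt
Reagents that add atoms: none
Why: Nuclear C-prenylation of the phenoxide in water, where the carbon between the two oxygens (C3) is the most nucleophilic site and the protic medium suppresses O-alkylation; a known direct route, accepted at modest efficiency because both materials are cheap.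

Step 2
Reactants: 3 2,4-dihydroxy-3-(3-methylbut-2-enyl)benzaldehyde
Product: 4 4-formyl-3-hydroxy-2-(3-methylbut-2-enyl)phenyl 2,2-dimethylpropanoate
Conditions: PivCl (1.05 equiv), Et3N, CH2Cl2, 0 °C
Reagents that add atoms: pivaloyl chloride, CC(C)(C)C(=O)Cl
Why: Chemoselective O-acylation of the more acidic 4-hydroxyl, the 2-hydroxyl being hydrogen-bonded to the formyl group and flanked on both sides; the pivalate is chosen because it should survive acid, fluoride, carbonate bases and 200 °C and leave by mild methanolysis.

Step 3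
Reactants: 4 4-formyl-3-hydroxy-2-(3-methylbut-2-enyl)phenyl 2,2-dimethylpropanoate
Product: 5 4-formyl-3-methoxy-2-(3-methylbut-2-enyl)phenyl 2,2-dimethylpropanoate
Conditions: MeI, K2CO3, DMF, rt
Reagents that add atoms: iodomethane, CI
Why: Williamson methylation of the remaining chelated phenol, which the hindered aryl pivalate should tolerate at room temperature.

Step 4
Reactants: 5 4-formyl-3-methoxy-2-(3-methylbut-2-enyl)phenyl 2,2-dimethylpropanoate
Product: 6 ethyl (Z)-3-hydroxy-2-[2-methoxy-3-(3-methylbut-2-enyl)-4-(2,2-dimethylpropanoyloxy)phenyl]prop-2-enoate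
Conditions: ethyl diazoacetate, HBF4·OEt2 (10 mol %), CH2Cl2, −78 °C
Reagents that add atoms: ethyl diazoacetate, CCOC(=O)C=[N+]=[N-]
Why: Acid-catalysed aldehyde–diazoacetate coupling of the Roskamp type diverted to a 1,2-aryl shift: the electron-rich ortho-methoxy aryl group migrates in preference to hydride as N2 leaves, which is the known one-step route from electron-rich benzaldehydes to 3-hydroxy-2-arylacrylates, and the product rests as the hydrogen-bonded Z enol.

Step 5
Reactants: 7 phloroglucinol
Product: 8 3,5-bis(methoxymethoxy)phenol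
Conditions: MOMCl (2.1 equiv), i-Pr2NEt, THF/DMF, 0 °C to rt
Reagents that add atoms: chloromethyl methyl ether, COCCl
Why: Statistical O-alkylation (MOM ether formation) with a hard electrophile that reacts at oxygen and not at carbon; the bis-ether is separated from the mono- and tris-ethers, which can be recycled.

Step 6
Reactants: 8 3,5-bis(methoxymethoxy)phenol
Product: 9 3,5-bis(methoxymethoxy)phenyl N-isopropylcarbamate
Conditions: i-PrNCO, Et3N (cat.), CH2Cl2, rt
Reagents that add atoms: isopropyl isocyanate, CC(C)N=C=O
Why: Base-catalysed addition of the phenol to the isocyanate (carbamoylation) installs a strong ortho-directing group that can later be removed under mild, non-acidic conditions.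

Step 7
Reactants: 9 3,5-bis(methoxymethoxy)phenyl N-isopropylcarbamate
Product: 13 3,5-bis(methoxymethoxy)-2-(trimethylsilyl)phenyl N-isopropylcarbamate, via N-silyl carbamate 10 (not isolated), via aryllithium 11 (not isolated), via N,C-disilyl carbamate 12 (not isolated)
Conditions: TMSOTf, TMEDA, Et2O, 0 °C to rt; n-BuLi, TMEDA, −78 °C; TMSCl, −78 °C to rt; aq NH4Cl
Reagents that add atoms: chlorotrimethylsilane, C[Si](C)(C)Cl
Why: Directed ortho-metalation: after transient N-silylation the carbamate, the strongest director on the ring, cooperates with the neighbouring acetal oxygen to guide n-BuLi to the carbon between them (two equivalent sites), and silylation at −78 °C should precede any anionic Fries migration.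

Step 8
Reactants: 13 3,5-bis(methoxymethoxy)-2-(trimethylsilyl)phenyl N-isopropylcarbamate
Product: 15 3,5-bis(methoxymethoxy)-2-(trimethylsilyl)phenyl trifluoromethanesulfonate, via silylphenol 14 (not isolated)
Conditions: DBU, Et2NH, MeCN, 40 °C; then PhNTf2, rt
Reagents that add atoms: N-phenylbis(trifluoromethanesulfonimide), O=S(=O)(N(c1ccccc1)S(=O)(=O)C(F)(F)F)C(F)(F)F
Why: One-pot carbamate cleavage and O-sulfonylation: DBU eliminates isopropyl isocyanate from the N–H carbamate (E1cB), diethylamine traps the isocyanate, and PhNTf2 triflates the phenoxide without disturbing the aryl–silicon bond or the acetals.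

Step 9
Reactants: 6 ethyl (Z)-3-hydroxy-2-[2-methoxy-3-(3-methylbut-2-enyl)-4-(2,2-dimethylpropanoyloxy)phenyl]prop-2-enoate; 15 3,5-bis(methoxymethoxy)-2-(trimethylsilyl)phenyl trifluoromethanesulfonate
Product: 18 3-[2-methoxy-3-(3-methylbut-2-enyl)-4-(2,2-dimethylpropanoyloxy)phenyl]-5,7-bis(methoxymethoxy)chromen-4-one, via 3,5-bis(methoxymethoxy)benzyne 16 (not isolated), via aryl anion adduct 17 (not isolated)
Conditions: CsF (4 equiv), THF, 65 °C; 15 (1.3 equiv) added in portions
Reagents that add atoms: none
Why: Proposed new method: fluoride deprotonates enol 6 and desilylates 15, releasing aryne 16; the terminal enolate oxygen should add to the aryne carbon distal to the C5 ether (future C8a) so that the aryl anion 17 sits at C4a beside the inductively stabilising C5–O bond, and this anion then attacks the cis-disposed ester carbonyl and expels ethoxide, forming O1–C8a and C4–C4a in one operation. The closest known reaction type is the fluoride-induced annulation of arynes with salicylate esters to xanthones (O-arylation followed by intramolecular acyl capture); a formylacetate enolate in place of the phenoxide has not been shown. Ring C closes by a 6-exo-trig addition–elimination of the C4a anion on the ester; no stereocentre is formed, and the Z enolate geometry needed for closure is reached because the delocalised enolate equilibrates. Regiochemistry on the aryne is secured by the C5 alkoxy group, which distorts the triple bond and sends nucleophiles to the remote carbon. Oxygen over carbon arylation is the selectivity at issue and is expected because the enol carbon is fully substituted and shielded by the twisted ortho-methoxy aryl ring, whereas the formyl-derived oxygen of the cesium enolate is unhindered. THF at 65 °C is used so that the solvent cannot protonate 17 before acyl capture, and the bifluoride formed from the enol proton should neutralise the released ethoxide and so protect the pivalate.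

Step 10
Reactants: 18 3-[2-methoxy-3-(3-methylbut-2-enyl)-4-(2,2-dimethylpropanoyloxy)phenyl]-5,7-bis(methoxymethoxy)chromen-4-one
Product: 19 5,7-dihydroxy-3-[2-methoxy-3-(3-methylbut-2-enyl)-4-(2,2-dimethylpropanoyloxy)phenyl]chromen-4-one
Conditions: p-TsOH·H2O (0.2 equiv), MeOH/THF, 45 °C
Reagents that add atoms: none
Why: Acid-catalysed transacetalisation in methanol cleaves both aryl MOM ethers (the 5-ether fastest, owing to the peri carbonyl), while the pivalate is acid-stable and the ring-B prenyl group has no free neighbouring hydroxyl with which to cyclise.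

Step 11
Reactants: 19 5,7-dihydroxy-3-[2-methoxy-3-(3-methylbut-2-enyl)-4-(2,2-dimethylpropanoyloxy)phenyl]chromen-4-one
Product: 20 3-[2-methoxy-3-(3-methylbut-2-enyl)-4-(2,2-dimethylpropanoyloxy)phenyl]-5,7-bis(prop-2-enyloxy)chromen-4-one
Conditions: allyl bromide (4 equiv), K2CO3, DMF, 60 °C
Reagents that add atoms: allyl bromide, C=CCBr
Why: Twofold Williamson O-allylation; the 7-hydroxyl reacts first, and excess allyl bromide with warming should also alkylate the hydrogen-bonded 5-hydroxyl, the only other free phenol.

Step 12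
Reactants: 20 3-[2-methoxy-3-(3-methylbut-2-enyl)-4-(2,2-dimethylpropanoyloxy)phenyl]-5,7-bis(prop-2-enyloxy)chromen-4-one
Product: 21 5,7-dihydroxy-3-[2-methoxy-3-(3-methylbut-2-enyl)-4-(2,2-dimethylpropanoyloxy)phenyl]-6,8-bis(prop-2-enyl)chromen-4-one
Conditions: PhNEt2, 200 °C, sealed tube
Reagents that add atoms: none
Why: Twofold aromatic Claisen rearrangement: the only free ring-A positions are C6 and C8, so ortho [3,3] shifts from O7 to C8 and from O5 to C6, or a para Claisen–Cope shift from O5 to C8 if C6 is already taken, all converge on the same 6,8-diallyl diphenol, and a simple allyl group has the same constitution whichever path it follows.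

Step 13
Reactants: 21 5,7-dihydroxy-3-[2-methoxy-3-(3-methylbut-2-enyl)-4-(2,2-dimethylpropanoyloxy)phenyl]-6,8-bis(prop-2-enyl)chromen-4-one
Product: 22 5,7-dihydroxy-3-[2-methoxy-3-(3-methylbut-2-enyl)-4-(2,2-dimethylpropanoyloxy)phenyl]-6,8-bis(3-methylbut-2-enyl)chromen-4-one
Conditions: second-generation Grubbs catalyst RuCl2(=CHPh)(PCy3)(H2IMes) (5 mol %), 2-methyl-2-butene/CH2Cl2, 40 °C, sealed
Reagents that add atoms: 2-methyl-2-butene, CC=C(C)C
Why: Olefin cross-metathesis of the two terminal allyl groups with excess 2-methyl-2-butene turns each into a prenyl group with release of propene, a standard allyl-to-prenyl exchange that tolerates free phenols and leaves the trisubstituted ring-B prenyl group unchanged.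

Step 14
Reactants: 22 5,7-dihydroxy-3-[2-methoxy-3-(3-methylbut-2-enyl)-4-(2,2-dimethylpropanoyloxy)phenyl]-6,8-bis(3-methylbut-2-enyl)chromen-4-one
Product: 23 5,7-dihydroxy-3-[4-hydroxy-2-methoxy-3-(3-methylbut-2-enyl)phenyl]-6,8-bis(3-methylbut-2-enyl)chromen-4-one (CNP0331360.0)
Conditions: K2CO3, MeOH, 40 °C; then aq NH4Cl
Reagents that add atoms: none
Why: Base-catalysed transesterification (methanolysis) of the aryl pivalate under mild carbonate conditions, which avoid the acid-induced chroman formation that three ortho-prenyl phenols would invite and the hydroxide-induced opening of the pyranone.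

**Compound list**

1 | 2,4-dihydroxybenzaldehyde | O=Cc1ccc(O)cc1O | starting material
2 | prenyl bromide (1-bromo-3-methylbut-2-ene) | CC(C)=CCBr | starting material
3 | 2,4-dihydroxy-3-(3-methylbut-2-enyl)benzaldehyde | O=Cc1ccc(O)c(CC=C(C)C)c1O | intermediate
4 | 4-formyl-3-hydroxy-2-(3-methylbut-2-enyl)phenyl 2,2-dimethylpropanoate | O=Cc1ccc(OC(=O)C(C)(C)C)c(CC=C(C)C)c1O | intermediate
5 | 4-formyl-3-methoxy-2-(3-methylbut-2-enyl)phenyl 2,2-dimethylpropanoate | COc1c(C=O)ccc(OC(=O)C(C)(C)C)c1CC=C(C)C | intermediate
6 | ethyl (Z)-3-hydroxy-2-[2-methoxy-3-(3-methylbut-2-enyl)-4-(2,2-dimethylpropanoyloxy)phenyl]prop-2-enoate | CCOC(=O)/C(=C\O)c1ccc(OC(=O)C(C)(C)C)c(CC=C(C)C)c1OC | intermediate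
7 | phloroglucinol | Oc1cc(O)cc(O)c1 | starting material
8 | 3,5-bis(methoxymethoxy)phenol | COCOc1cc(O)cc(OCOC)c1 | intermediate
9 | 3,5-bis(methoxymethoxy)phenyl N-isopropylcarbamate | COCOc1cc(OCOC)cc(OC(=O)NC(C)C)c1 | intermediate
10 | 3,5-bis(methoxymethoxy)phenyl N-isopropyl-N-(trimethylsilyl)carbamate | COCOc1cc(OCOC)cc(OC(=O)N(C(C)C)[Si](C)(C)C)c1 | intermediate (not isolated)
11 | 2-[N-isopropyl-N-(trimethylsilyl)carbamoyloxy]-4,6-bis(methoxymethoxy)phenyllithium | COCOc1cc(OCOC)c([Li])c(OC(=O)N(C(C)C)[Si](C)(C)C)c1 | intermediate (not isolated)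
12 | 3,5-bis(methoxymethoxy)-2-(trimethylsilyl)phenyl N-isopropyl-N-(trimethylsilyl)carbamate | COCOc1cc(OCOC)c([Si](C)(C)C)c(OC(=O)N(C(C)C)[Si](C)(C)C)c1 | intermediate (not isolated)
13 | 3,5-bis(methoxymethoxy)-2-(trimethylsilyl)phenyl N-isopropylcarbamate | COCOc1cc(OCOC)c([Si](C)(C)C)c(OC(=O)NC(C)C)c1 | intermediate
14 | 3,5-bis(methoxymethoxy)-2-(trimethylsilyl)phenol (formed as its amidinium phenoxide) | COCOc1cc(O)c([Si](C)(C)C)c(OCOC)c1 | intermediate (not isolated)
15 | 3,5-bis(methoxymethoxy)-2-(trimethylsilyl)phenyl trifluoromethanesulfonate | COCOc1cc(OCOC)c([Si](C)(C)C)c(OS(=O)(=O)C(F)(F)F)c1 | intermediate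
16 | 3,5-bis(methoxymethoxy)benzyne | COCOC1=CC(OCOC)=CC#C1 | intermediate (not isolated)
17 | cesium 2-{(Z)-3-ethoxy-2-[2-methoxy-3-(3-methylbut-2-enyl)-4-(2,2-dimethylpropanoyloxy)phenyl]-3-oxoprop-1-enoxy}-4,6-bis(methoxymethoxy)benzenide | CCOC(=O)/C(=C\Oc1cc(OCOC)cc(OCOC)[c-]1)c1ccc(OC(=O)C(C)(C)C)c(CC=C(C)C)c1OC.[Cs+] | intermediate (not isolated)
18 | 3-[2-methoxy-3-(3-methylbut-2-enyl)-4-(2,2-dimethylpropanoyloxy)phenyl]-5,7-bis(methoxymethoxy)chromen-4-one | COCOc1cc(OCOC)c2c(=O)c(-c3ccc(OC(=O)C(C)(C)C)c(CC=C(C)C)c3OC)coc2c1 | intermediate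
19 | 5,7-dihydroxy-3-[2-methoxy-3-(3-methylbut-2-enyl)-4-(2,2-dimethylpropanoyloxy)phenyl]chromen-4-one | Oc1cc(O)c2c(=O)c(-c3ccc(OC(=O)C(C)(C)C)c(CC=C(C)C)c3OC)coc2c1 | intermediate
20 | 3-[2-methoxy-3-(3-methylbut-2-enyl)-4-(2,2-dimethylpropanoyloxy)phenyl]-5,7-bis(prop-2-enyloxy)chromen-4-one | C=CCOc1cc(OCC=C)c2c(=O)c(-c3ccc(OC(=O)C(C)(C)C)c(CC=C(C)C)c3OC)coc2c1 | intermediate
21 | 5,7-dihydroxy-3-[2-methoxy-3-(3-methylbut-2-enyl)-4-(2,2-dimethylpropanoyloxy)phenyl]-6,8-bis(prop-2-enyl)chromen-4-one | C=CCc1c(O)c(CC=C)c2occ(-c3ccc(OC(=O)C(C)(C)C)c(CC=C(C)C)c3OC)c(=O)c2c1O | intermediate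
22 | 5,7-dihydroxy-3-[2-methoxy-3-(3-methylbut-2-enyl)-4-(2,2-dimethylpropanoyloxy)phenyl]-6,8-bis(3-methylbut-2-enyl)chromen-4-one | CC(C)=CCc1c(O)c(CC=C(C)C)c2occ(-c3ccc(OC(=O)C(C)(C)C)c(CC=C(C)C)c3OC)c(=O)c2c1O | intermediate
23 | 5,7-dihydroxy-3-[4-hydroxy-2-methoxy-3-(3-methylbut-2-enyl)phenyl]-6,8-bis(3-methylbut-2-enyl)chromen-4-one | COc1c(-c2coc3c(CC=C(C)C)c(O)c(CC=C(C)C)c(O)c3c2=O)ccc(O)c1CC=C(C)C | target

**Step count and risks**

Total steps: 14. Longest linear sequence: 10 steps (steps 1–4 and 9–14; the phloroglucinol branch, steps 5–8 and 9–14, is equally long).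

Steps most likely to fail:

1. Step 9 (Proposed new method). The ambident enolate may be arylated at carbon instead of oxygen, after which the aryl anion would add to the formyl group and the adduct would fragment (net insertion into the C–CHO bond). The aryl anion may also be protonated before it reaches the ester, leaving an uncyclised aryl enol ether, and surplus aryne may undergo an ene reaction with the prenyl olefin. The fallback uses known chemistry only, sets out from aldehyde 5, uses silyl triflate 15 and returns to the route at 18. Wittig reaction of 5 with Ph3P=CHOMe (from (methoxymethyl)triphenylphosphonium chloride and t-BuOK, THF, 0 °C) should give the enol ether 4-(2-methoxyethenyl)-3-methoxy-2-(3-methylbut-2-enyl)phenyl 2,2-dimethylpropanoate F1 as an E/Z mixture. Mild aqueous acid (1 M HCl, THF, rt) should hydrolyse it to the arylacetaldehyde 3-methoxy-2-(3-methylbut-2-enyl)-4-(2-oxoethyl)phenyl 2,2-dimethylpropanoate F2. Pinnick oxidation (NaClO2, NaH2PO4, 2-methyl-2-butene, t-BuOH/H2O) should then give 2-[2-methoxy-3-(3-methylbut-2-enyl)-4-(2,2-dimethylpropanoyloxy)phenyl]acetic acid F3. Heating F3 with 15 and CsF in THF (sealed tube, about 125 °C) effects the known aryne insertion into the C–O bond of a carboxylic acid: the carboxylate oxygen adds at the distal aryne carbon and the acyl group migrates to the adjacent carbanion. This should give the deoxybenzoin 1-[2-hydroxy-4,6-bis(methoxymethoxy)phenyl]-2-[2-methoxy-3-(3-methylbut-2-enyl)-4-(2,2-dimethylpropanoyloxy)phenyl]ethanone F4. Condensation of F4 with Me2NCH(OMe)2 (toluene, 90 °C) supplies C2 and closes the pyranone to 18.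

2. Step 4. Hydride instead of aryl migration would give the β-keto ester, and the acid catalyst may add to the prenyl olefin. The fallback sets out from 5 and returns at 6. Darzens condensation of 5 with ethyl chloroacetate and t-BuOK (THF, −20 °C) should give ethyl trans-3-[2-methoxy-3-(3-methylbut-2-enyl)-4-(2,2-dimethylpropanoyloxy)phenyl]oxirane-2-carboxylate F5 (racemic). BF3·OEt2 (CH2Cl2, −40 °C) should then open the epoxide at the benzylic carbon, and a 1,2-shift of the ester group (Meinwald-type rearrangement) delivers the formylacetate, which tautomerises to 6.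

3. Step 7. Metalation may occur between the two acetal oxygens (C4) instead of between carbamate and acetal, giving the regioisomeric silane, or the carbamoyl group may migrate to carbon on warming. The fallback sets out from 8, bypasses the carbamate and returns at 15. Bromination of 8 with N-bromosuccinimide (CH2Cl2, −78 °C) ortho to the free hydroxyl should give 2-bromo-3,5-bis(methoxymethoxy)phenol F6. Silylation with HN(SiMe3)2 (THF, 70 °C) gives [2-bromo-3,5-bis(methoxymethoxy)phenoxy]trimethylsilane F7. n-BuLi (THF, −100 to −78 °C) then triggers bromine–lithium exchange and O-to-C silyl migration (retro-Brook) to the lithium phenoxide of 14, which Tf2O converts into 15.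

Further compounds
F1 | step 9 | 4-(2-methoxyethenyl)-3-methoxy-2-(3-methylbut-2-enyl)phenyl 2,2-dimethylpropanoate (E/Z mixture) | COC=Cc1ccc(OC(=O)C(C)(C)C)c(CC=C(C)C)c1OC
F2 | step 9 | 3-methoxy-2-(3-methylbut-2-enyl)-4-(2-oxoethyl)phenyl 2,2-dimethylpropanoate | O=CCc1ccc(OC(=O)C(C)(C)C)c(CC=C(C)C)c1OC
F3 | step 9 | 2-[2-methoxy-3-(3-methylbut-2-enyl)-4-(2,2-dimethylpropanoyloxy)phenyl]acetic acid | OC(=O)Cc1ccc(OC(=O)C(C)(C)C)c(CC=C(C)C)c1OC
F4 | step 9 | 1-[2-hydroxy-4,6-bis(methoxymethoxy)phenyl]-2-[2-methoxy-3-(3-methylbut-2-enyl)-4-(2,2-dimethylpropanoyloxy)phenyl]ethanone | COCOc1cc(O)c(C(=O)Cc2ccc(OC(=O)C(C)(C)C)c(CC=C(C)C)c2OC)c(OCOC)c1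
F5 | step 4 | ethyl trans-3-[2-methoxy-3-(3-methylbut-2-enyl)-4-(2,2-dimethylpropanoyloxy)phenyl]oxirane-2-carboxylate (racemic, one enantiomer drawn) | CCOC(=O)[C@H]1O[C@@H]1c1ccc(OC(=O)C(C)(C)C)c(CC=C(C)C)c1OC
F6 | step 7 | 2-bromo-3,5-bis(methoxymethoxy)phenol | COCOc1cc(O)c(Br)c(OCOC)c1
F7 | step 7 | [2-bromo-3,5-bis(methoxymethoxy)phenoxy]trimethylsilane | COCOc1cc(O[Si](C)(C)C)c(Br)c(OCOC)c1
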